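Decide the next charge.

solid substrate 0.050 M; partner 0.0750 M; protic impurity 1.00 mM; time 10 h

1. the target and solid product together standing at 10 h, as a percentage of the solid substrate charged
2. the change that raises the amount of target and solid product together at 10 h, in percent of the solid substrate charged most ("none" if none brings more than 2 percentage points) (Wednesday's / Sunday's / Monday's / Thursday's / none)
3. amount of target and solid product together at 10 h, in percent of the solid substrate charged, after Wednesday's

- Wednesday's: doubling the amount of partner, all else as stated
- Sunday's: doubling the solubility in step 4, all else as stated
- Monday's: doubling the solubility in step 1, all else as stated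
- Thursday's: doubling the dissolution coefficient of step 4, all else as stated

- for target the solid product is counted in
- as a solid, counted per litre of solution: solid substrate, solid product
- at the start none of the solid substrate is in solution
- run time (flask): 10 h

    solid substrate ⇌ dissolved substrate, rate k1*(cs1 - [dissolved substrate]) while solid is left; crystals form when [dissolved substrate] > cs1 (cs1 = 21 mM, k1 = 2.04 h⁻¹)
    dissolved substrate + partner → target (k2 = 84.0 L mol⁻¹ h⁻¹)
    partner → side product (k3 = 1.91 h⁻¹)
    solid product ⇌ target, rate k4*(cs4 - [target]) while solid is left; crystals form when [target] > cs4 (cs4 = 17 mM, k4 = 2.43 h⁻¹)
    target ⇌ isomer of the product (K5 = 1.5, k5 = 0.142 h⁻¹)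
    partner ⇌ dormant form (K6 = 0.32, k6 = 0.175 h⁻¹)
    partner + protic impurity → quenched reagent (k7 = 35.6 L mol⁻¹ h⁻¹)

Ask first what the end state is. Target and isomer of the product settle at the ratio 1.5, so target ends as 40.0% of what was made, and the approach runs at 0.237 h⁻¹. Call the share of made target still standing as target at 10 h, with no crystals present and counting from the start, the kept fraction: 45.6%.

Then reckon what is made, as a race for partner. Step 3 takes it at 1.91 h⁻¹, step 2 at k2 times c(dissolved substrate). Ignoring what step 2 draws off, c(dissolved substrate) climbs towards 21 mM, so a partner molecule meets about 10.8 mM on average over its life. Step 2 then wins 32.3% of the partner, which makes 24.2 mM and, with the kept fraction, gives my y of 22.1%.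

For the decision, doubling partner at that share makes 48.4 mM. Doubling the solubility in step 1 makes 36.6 mM, which is less than Wednesday's. My base figure lies above 17 mM, so I keep the step 4 changes open. Charge more partner.

The forecast agrees on the choice but not on the base: 15%, Wednesday's, and 29% after it. Its ground is that "The partner is lost quickly to its first-order side reaction", and it puts the target made at about 16 mM, under the solubility, where mine lies above.

The flask gives 15.7%, and 27.2% after Wednesday's, which gains 12 percentage points against 7.9 points for Monday's. Sunday's and Thursday's bring 0 points, and solid product stands at 0% at 10.0 h.

Divide y by the kept fraction: the flask made about 17.2 mM, or 22.9% of the partner, less than my reckoned 24.2 mM. The main loss is the turning of partner into side product: struck out, the answer rises from 15.7% to 68.8%. In the neighbour charged with 0.030 M of partner, isomer of the product stands at 8.00% at the end, so the kept fraction predicts target at 6.71%; that flask gives 7.08%.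

All constants are made up; the result is computed.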